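Each substrate molecule that reacts becomes one product molecule, so the two substrates and the two products together stay at the charge, apart from the 0.0250% the catalyst can hold. Left-handed substrate leaves through catalyst intermediate A and gives left-handed product. Right-handed substrate leaves through catalyst intermediate B and gives right-handed product. They start equal, so their gap counts the surplus of left-handed product made, whatever the rates.

in all of them: gas 200 mM (held)
- cedar: left-handed substrate 2 M; right-handed substrate 2 M; free catalyst 1 mM; added ligand 3.1 mM; run made earlier
- elm: left-handed substrate 2 M; right-handed substrate 2 M; free catalyst 1 mM; added ligand 4.8 mM; run made earlier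
- flask: left-handed substrate 2.0 M; right-handed substrate 2.0 M; free catalyst 1.0 mM; added ligand 2.2 mM; time 80 min

- cedar (time / min: left-handed substrate / %, right-handed substrate / %): 6.00: 49.6, 48.8; 15.0: 48.4, 49.3; 20.0: 47.4, 49.1; 30.0: 45.9, 48.8; 40.0: 44.7, 48.1; 50.0: 42.8, 47.6
- elm (time / min: left-handed substrate / %, right-handed substrate / %): 6.00: 49.4, 49.6; 15.0: 48.4, 49.3; 20.0: 47.5, 49.0; 30.0: 46.7, 48.2; 40.0: 44.7, 48.1; 50.0: 43.8, 47.7

(each reading ± 0.5 percentage points)

- free catalyst is single-handed; left-handed substrate and right-handed substrate are mirror images of each other, charged as a racemate, each of them at the stated concentration
- at the start none of coupling partner is dissolved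
- steps thought possible: free catalyst + right-handed substrate <-> catalyst intermediate B; free catalyst + left-handed substrate <-> catalyst intermediate A; left-handed product <-> right-handed product; coupling partner + catalyst intermediate A -> free catalyst + left-handed product; coupling partner + catalyst intermediate B -> free catalyst + right-handed product; free catalyst + added ligand <-> idle complex; gas <-> coupling partner
- an excess is the difference of the two amounts in percent of their sum
- an excess is below zero if the other one leads

- part of the left-handed substrate and right-handed substrate charged together that has reacted at 80 min
- excess of left-handed product over right-handed product in the product at 80 min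
- excess of right-handed substrate over left-handed substrate among what is left of the two at 80 min

I pool cedar and elm at 50.0 min. The gap c(right-handed substrate) minus c(left-handed substrate) sums to 8.7 percentage points, and the total lost sums to 18 points. Their quotient is 48.1%. This is the made excess m, the gap divided by the total lost. It is a reading, and the gap carries the scatter of four readings.

Racemisation, the step left-handed product to right-handed product, touches no substrate, so the gap can't see it. I take m as my estimate of the excess made in the flask, although cedar and elm held 3.1 mM and 4.8 mM of added ligand and the flask holds 2.2 mM. I put eP at or below m, by an amount I can't read, since the readings are of substrates. eS is then m times the reacted part over the unreacted part.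

The forecast gives c 15.2%, eP 44% and eS 7.9%, taking the excess from loss rates fitted through the origin of the two runs: “Depletion of the left-handed substrate lowers this slightly”. With its c, my rule gives eS 8.62%, not its figure.

The flask gives c 15.8%, eP 7.82% and eS 8.69%.

    free catalyst + right-handed substrate ⇌ catalyst intermediate B (K = 0.450 /M, k = 140 /M/min)
    free catalyst + left-handed substrate ⇌ catalyst intermediate A (K = 0.570 /M, k = 820 /M/min)
    left-handed product ⇌ right-handed product (k = 0.0370 /min)
    coupling partner + catalyst intermediate A → free catalyst + left-handed product (k = 370 /M/min)
    coupling partner + catalyst intermediate B → free catalyst + right-handed product (k = 160 /M/min)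
    free catalyst + added ligand ⇌ idle complex, settled at all times (K = 620 /M)
    gas ⇌ coupling partner, rate k7*(csat - [coupling partner]) (kL = 0.0640 /min)

In this flask the half-life of left-handed product by its conversion into right-handed product, forward rate alone, is 19 min, shorter than the 80 min of the run, and the eP of 7.82% is 16.3% of m. A neighbour flask charged with 0.0088 M of added ligand reaches c 11.6% and eP 8.37%, which is 17.4% of m.

The data are simulated on assumed constants.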